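The 1,2-dioxolane (O1, O2, C3 bearing CH2CO2H, C4, C5 bearing the side chain) is cut at C3–C4 and O1–C5, on both sides of the C4 methylene that separates its two fully substituted carbons. C3 is then a peroxycarbenium carbon and C4/C5 a 2-methyl-1-alkene carrying the whole side chain. The key step, a catalytic asymmetric formal [3+2] annulation, ionises a racemic triethylsilyl peroxyketal of methyl acetoacetate with a confined chiral acid; the alkene CH2 adds to the cation and the silylated peroxide oxygen closes the ring on the tertiary cation. One operation joins both fragments, forms both quaternary centres and brings in the O–O bond intact.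

Key step: step 9

Assumption: the sense of induction of the chiral acid cannot be predicted from first principles; the acid is used as the enantiomer that delivers the drawn configuration in a test reaction.

Step 1
Reactants: 1 (R)-citronellyl bromide, (6R)-8-bromo-2,6-dimethyloct-2-ene; 2 2-phenylethylmagnesium chloride
Product: 3 [(5S)-5,9-dimethyldec-8-en-1-yl]benzene
Conditions: Li2CuCl4 (3 mol %), THF, −20 °C to rt
Reagents that add atoms: none
Why: Kochi-type copper-catalysed sp3–sp3 cross-coupling of a primary bromide with a primary Grignard reagent; the distal methyl stereocentre comes from the chiral pool and is not touched.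

Step 2
Reactants: 3 [(5S)-5,9-dimethyldec-8-en-1-yl]benzene
Product: 5 (4S)-4-methyl-8-phenyloctan-1-ol, via secondary ozonide 4 (not isolated)
Conditions: O3, CH2Cl2, −78 °C; then NaBH4, MeOH, −78 °C to rt
Reagents that add atoms: ozone, [O-][O+]=O
Why: Ozonolysis with reductive borohydride work-up; the electron-rich trisubstituted alkene should be cleaved long before the benzene ring reacts.

Step 3
Reactants: 5 (4S)-4-methyl-8-phenyloctan-1-ol
Product: 6 [(5S)-8-bromo-5-methyloctyl]benzene
Conditions: CBr4, PPh3, CH2Cl2, 0 °C
Reagents that add atoms: carbon tetrabromide, BrC(Br)(Br)Br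
Why: Appel bromination of a primary alcohol under neutral conditions, remote from the stereocentre.

Step 4
Reactants: 7 (R)-propylene oxide, (2R)-2-methyloxirane; 8 isopropenylmagnesium bromide
Product: 9 (2R)-4-methylpent-4-en-2-ol
Conditions: CuI (10 mol %), THF, −30 to 0 °C; aq NH4Cl
Reagents that add atoms: none
Why: Copper-catalysed ring opening of a terminal epoxide by an alkenyl Grignard reagent at the unsubstituted carbon; the carbinol stereocentre is carried over unchanged from the epoxide.

Step 5
Reactants: 9 (2R)-4-methylpent-4-en-2-ol
Product: 10 (2R)-4-methylpent-4-en-2-yl 4-methylbenzenesulfonate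
Conditions: TsCl, Et3N, DMAP (cat.), CH2Cl2, 0 °C
Reagents that add atoms: p-toluenesulfonyl chloride, Cc1ccc(cc1)S(=O)(=O)Cl
Why: O-sulfonylation of a secondary alcohol, which leaves the C–O bond and its configuration intact.

Step 6
Reactants: 6 [(5S)-8-bromo-5-methyloctyl]benzene; 10 (2R)-4-methylpent-4-en-2-yl 4-methylbenzenesulfonate
Product: 12 (4R,8S)-2,4,8-trimethyl-12-phenyldodec-1-ene, via Grignard reagent 11 (not isolated)
Conditions: 6, Mg, THF, 40 °C; then 10, CuI (10 mol %), TMEDA (20 mol %), LiOMe, THF, 0 °C
Reagents that add atoms: none
Why: Copper-catalysed SN2 cross-coupling of a secondary alkyl tosylate with a primary alkyl Grignard reagent; displacement with inversion sets C4, and the descriptor stays R only because the CIP priorities change.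

Step 7
Reactants: 13 methyl 3-methylbut-3-enoate
Product: 15 methyl 3-hydroperoxy-3-methoxybutanoate (racemic), via carbonyl oxide 14 (not isolated)
Conditions: O3, MeOH/CH2Cl2, −78 °C
Reagents that add atoms: ozone, [O-][O+]=O; methanol, CO
Why: Ozonolysis in methanol; Criegee fragmentation of the primary ozonide should give the more substituted carbonyl oxide and formaldehyde, and methanol traps the carbonyl oxide as the α-methoxy hydroperoxide.

Step 8
Reactants: 15 methyl 3-hydroperoxy-3-methoxybutanoate
Product: 16 methyl 3-methoxy-3-[(triethylsilyl)peroxy]butanoate (racemic)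
Conditions: Et3SiCl, imidazole, DMF, 0 °C
Reagents that add atoms: chlorotriethylsilane, CC[Si](Cl)(CC)CC
Why: O-silylation of the hydroperoxide with a weak base, expected to be faster than attack of the hydroperoxide on the neighbouring ester.

Step 9
Reactants: 12 (4R,8S)-2,4,8-trimethyl-12-phenyldodec-1-ene; 16 methyl 3-methoxy-3-[(triethylsilyl)peroxy]butanoate
Product: 19 methyl 2-[(3R,5R)-5-[(2R,6S)-2,6-dimethyl-10-phenyldecyl]-3,5-dimethyl-1,2-dioxolan-3-yl]acetate, via peroxycarbenium ion 17 (not isolated), via tertiary carbocation 18 (not isolated)
Conditions: imidodiphosphorimidate Brønsted acid (whichever enantiomer gives the (3R,5R) product; two homochiral 3,3'-bis[3,5-bis(trifluoromethyl)phenyl]-BINOL phosphoryl units bridged by nitrogen, each P=N–SO2CF3; 5 mol %), 4 Å MS, methylcyclohexane/CH2Cl2, −78 °C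
Reagents that add atoms: none
Why: Proposed new method: the chiral acid (after the first turnover its triethylsilyl form) removes the methoxy group of 16 as Et3SiOMe and leaves the planar peroxycarbenium ion 17 inside the confined chiral anion, so both enantiomers of racemic 16 converge; the CH2 terminus of 12 then adds to the cationic carbon (C3–C4 bond) and the tertiary cation 18 is captured by the silylated distal peroxide oxygen (O1–C5 bond), which hands Et3Si+ back to the anion and closes the catalytic cycle. The closest known reaction types are the SnCl4-promoted annulation of triethylsilyl peroxyketals with alkenes to 1,2-dioxolanes, which gives no absolute control, and silylium imidodiphosphorimidate counteranion catalysis of oxocarbenium ions with weakly nucleophilic alkenes. The dioxolane closes by collapse of a cation with oxygen, a stepwise formal [3+2] annulation that is 5-endo with respect to the former C=C bond. C3 is set by the anion-controlled face of 17 in the C–C bond formation; C5 is set in the ring closure, where the anion pocket should reinforce the intrinsic bias for the envelope that keeps the two methyl groups cis and pseudo-axial and the two larger arms pseudo-equatorial. The step needs Markovnikov regioselectivity, secured by the 1,1-disubstituted alkene of 12 (only the tertiary cation can form), and ring closure ahead of proton loss or hydride shift, secured by the O–SiEt3 group of 16, which keeps the distal oxygen nucleophilic and leaves as the chain carrier. The two remote stereocentres of 12 take no part, so the outcome rests on catalyst control alone.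

Step 10
Reactants: 19 methyl 2-[(3R,5R)-5-[(2R,6S)-2,6-dimethyl-10-phenyldecyl]-3,5-dimethyl-1,2-dioxolan-3-yl]acetate
Product: 20 2-[(3R,5R)-5-[(2R,6S)-2,6-dimethyl-10-phenyldecyl]-3,5-dimethyl-1,2-dioxolan-3-yl]acetic acid
Conditions: LiOH·H2O, THF/H2O, 0 °C to rt; then dilute aq HCl
Reagents that add atoms: lithium hydroxide, [Li+].[OH-]
Why: Saponification of the methyl ester; C3 and C5 carry no hydrogen, so Kornblum–DeLaMare cleavage of the peroxide cannot occur and no stereocentre can epimerise.

Compound list
1 | (R)-citronellyl bromide, (6R)-8-bromo-2,6-dimethyloct-2-ene | C[C@@H](CCBr)CCC=C(C)C | starting material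
2 | 2-phenylethylmagnesium chloride | Cl[Mg]CCc1ccccc1 | starting material
3 | [(5S)-5,9-dimethyldec-8-en-1-yl]benzene | C[C@@H](CCCCc1ccccc1)CCC=C(C)C | intermediate
4 | 3,3-dimethyl-5-[(3S)-3-methyl-7-phenylheptyl]-1,2,4-trioxolane (secondary ozonide, not isolated) | C[C@@H](CCCCc1ccccc1)CCC1OOC(C)(C)O1 | intermediate
5 | (4S)-4-methyl-8-phenyloctan-1-ol | C[C@@H](CCCCc1ccccc1)CCCO | intermediate
6 | [(5S)-8-bromo-5-methyloctyl]benzene | C[C@@H](CCCCc1ccccc1)CCCBr | intermediate
7 | (R)-propylene oxide, (2R)-2-methyloxirane | C[C@@H]1CO1 | starting material
8 | isopropenylmagnesium bromide | CC(=C)[Mg]Br | starting material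
9 | (2R)-4-methylpent-4-en-2-ol | C[C@@H](O)CC(C)=C | intermediate
10 | (2R)-4-methylpent-4-en-2-yl 4-methylbenzenesulfonate | C[C@@H](OS(=O)(=O)c1ccc(C)cc1)CC(C)=C | intermediate
11 | [(4S)-4-methyl-8-phenyloctyl]magnesium bromide (not isolated) | C[C@@H](CCCCc1ccccc1)CCC[Mg]Br | intermediate
12 | (4R,8S)-2,4,8-trimethyl-12-phenyldodec-1-ene | C[C@@H](CCCCc1ccccc1)CCC[C@@H](C)CC(C)=C | intermediate
13 | methyl 3-methylbut-3-enoate | COC(=O)CC(C)=C | starting material
14 | carbonyl oxide of methyl acetoacetate (not isolated) | COC(=O)CC(C)=[O+][O-] | intermediate
15 | methyl 3-hydroperoxy-3-methoxybutanoate (racemic) | COC(=O)CC(C)(OC)OO | intermediate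
16 | methyl 3-methoxy-3-[(triethylsilyl)peroxy]butanoate (racemic) | COC(=O)CC(C)(OC)OO[Si](CC)(CC)CC | intermediate
17 | O-triethylsilyl peroxycarbenium ion of methyl acetoacetate, paired with the chiral anion (not isolated) | COC(=O)CC(C)=[O+]O[Si](CC)(CC)CC | intermediate
18 | open-chain tertiary carbocation with the (3R) peroxy carbon already set (not isolated) | C[C@@H](CCCCc1ccccc1)CCC[C@@H](C)C[C+](C)C[C@](C)(CC(=O)OC)OO[Si](CC)(CC)CC | intermediate
19 | methyl 2-[(3R,5R)-5-[(2R,6S)-2,6-dimethyl-10-phenyldecyl]-3,5-dimethyl-1,2-dioxolan-3-yl]acetate | C[C@@H](CCCCc1ccccc1)CCC[C@@H](C)C[C@]1(C)C[C@](C)(CC(=O)OC)OO1 | intermediate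
20 | 2-[(3R,5R)-5-[(2R,6S)-2,6-dimethyl-10-phenyldecyl]-3,5-dimethyl-1,2-dioxolan-3-yl]acetic acid | C[C@@H](CCCCc1ccccc1)CCC[C@@H](C)C[C@]1(C)C[C@](C)(CC(=O)O)OO1 | target

Total step count: 10. Longest linear sequence: 6 steps (1, 2, 3, 6, 9, 10).

Steps most likely to fail

Step 9. The chiral anion may fail to select one face of the peroxycarbenium ion or one face in the ring closure, and proton loss or hydride shift in the tertiary cation may compete with closure. The fallback gives up catalyst control and uses known chemistry. It sets out from 12 and 16, which are combined with stoichiometric SnCl4 in CH2Cl2 at −78 °C, the established annulation of triethylsilyl peroxyketals with 1,1-disubstituted alkenes. This should give methyl 2-[3,5-dimethyl-5-[(2R,6S)-2,6-dimethyl-10-phenyldecyl]-1,2-dioxolan-3-yl]acetate as the mixture of its four ring stereoisomers F1. Because the side chain is a single enantiomer, all four are diastereomers. Chromatography on silica gel should separate the cis from the trans ring isomers, and preparative HPLC on a cellulose carbamate chiral stationary phase should separate the (3R,5R) from the (3S,5S) isomer. The route is rejoined at 19.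

Step 6. E2 elimination of the homoallylic secondary tosylate to a diene, or partial loss of stereospecificity through a radical pathway at copper, may erode yield or the configuration at C4. The fallback sets C4 by conjugate addition instead of substitution. It sets out from Grignard reagent 11 (made from 6), which is added to (E)-pent-3-en-2-one with CuBr·SMe2 (5 mol %) and the ligand (S)-1-[(R)-2-(diphenylphosphino)ferrocenyl]ethyldicyclohexylphosphine, or its mirror image, whichever gives the 4R sense, in t-BuOMe at −75 °C. This should give (4R,8S)-4,8-dimethyl-12-phenyldodecan-2-one F2. Wittig methylenation (Ph3PCH3Br, KOtBu, THF, 0 °C) then returns the route at 12.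

Step 10. Hydroxide may form the ester enolate, which can expel the ring peroxide oxygen by β-elimination and open the dioxolane. The fallback moves the ester cleavage from hydroxide to an enzyme of the carboxylesterase class (pig liver esterase, phosphate buffer pH 7 with acetone as cosolvent, 25 °C), so that no base able to form the enolate is present. It sets out from 19 and comes back at 20 without any new compound.

Further compounds
F1 | step 9 | methyl 2-[3,5-dimethyl-5-[(2R,6S)-2,6-dimethyl-10-phenyldecyl]-1,2-dioxolan-3-yl]acetate, mixture of the four ring stereoisomers | C[C@@H](CCCCc1ccccc1)CCC[C@@H](C)CC1(C)CC(C)(CC(=O)OC)OO1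
F2 | step 6 | (4R,8S)-4,8-dimethyl-12-phenyldodecan-2-one | C[C@@H](CCCCc1ccccc1)CCC[C@@H](C)CC(C)=O
F0 | step 10 | none | none
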